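**Plan**

1. Numbering: C1 (methyl-bearing fusion carbon), C2, C3, C4 (isopropyl carbinol), C5 (fusion CH), C6 (ester carbon), C7, C8 (methyl-bearing alkene carbon), C9, C10; five-membered ring C1–C5, seven-membered ring C1, C5–C10.
2. Feature: the tertiary carbinol C4 is bonded to C5, and C5 lies between quaternary C1 and a C6 carbonyl. A C5 carbenoid held by a C6 ketone in the seven-membered ring can therefore insert into the C4–H bond of a silyl-protected secondary carbinol on the C1 side chain.
3. Cuts: the ester C6–O acyl bond, then C4–C5 (carbenoid C–H insertion), then C1–C2 (conjugate addition), then C6–C7/C7–C8 and C8–CH3 (one-carbon ring expansion of a methylated cyclohexanone).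
4. Forward: side-chain bromide → conjugate addition to 3-methylcyclohexenone (C1) → α-methylation and Saegusa–Ito expansion to the seven-membered enone → diazo transfer at C5 → insertion closes the five-membered ring. The alkene stays in conjugation (C7=C8) until the ring fusion is set, then is moved to C8=C9 before reduction and acylation.
5. Stereochemistry: C4 from Ru–BINAP hydrogenation, carried through the insertion with retention; C1 from ligand-controlled copper catalysis; C5 by equilibration to the trans fusion; C6 by hydride delivery from the C4 hydroxyl.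

Key step: step 11

Remark: the ring-fusion selectivity of the insertion is not relied on; C5 is α to the C6 ketone and is set in step 12, where the trans fusion (C4–O, not isopropyl, syn to C6) is taken to be the more stable arrangement.

**Route**

Step 1
Reactants: 1 methyl 4-methyl-3-oxopentanoate
Product: 2 methyl (R)-3-hydroxy-4-methylpentanoate
Conditions: H2 (50 atm), RuCl2[(S)-BINAP] (0.1 mol %), MeOH, 50 °C
Reagents that add atoms: none
Why: Noyori asymmetric hydrogenation of a β-keto ester; (S)-BINAP delivers hydrogen in the sense that gives (S)-3-hydroxybutanoate from acetoacetate, which here carries the descriptor R because isopropyl outranks CH2CO2Me, and this sets the future C4.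

Step 2
Reactants: 2 methyl (R)-3-hydroxy-4-methylpentanoate
Product: 3 methyl (R)-4-methyl-3-(triethylsilyloxy)pentanoate
Conditions: Et3SiCl, imidazole, DMF, 0 °C → rt
Reagents that add atoms: chlorotriethylsilane, CC[Si](Cl)(CC)CC
Why: O-silylation of a secondary alcohol; the triethylsilyl ether is small enough to leave the carbinol C–H accessible, keeps the oxygen lone pairs that activate it, and can later be removed from a tertiary position.

Step 3
Reactants: 3 methyl (R)-4-methyl-3-(triethylsilyloxy)pentanoate
Product: 4 (R)-4-methyl-3-(triethylsilyloxy)pentan-1-ol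
Conditions: i-Bu2AlH (2.5 equiv), CH2Cl2, −78 → 0 °C
Reagents that add atoms: none
Why: Hydride reduction of an ester to the primary alcohol; the silyl ether and the stereocentre are not touched.

Step 4
Reactants: 4 (R)-4-methyl-3-(triethylsilyloxy)pentan-1-ol
Product: 5 (R)-1-bromo-4-methyl-3-(triethylsilyloxy)pentane
Conditions: CBr4, PPh3, 2,6-lutidine, CH2Cl2, 0 °C
Reagents that add atoms: carbon tetrabromide, BrC(Br)(Br)Br
Why: Appel bromination (SN2 at the primary carbon), buffered so that the silyl ether survives.

Step 5
Reactants: 5 (R)-1-bromo-4-methyl-3-(triethylsilyloxy)pentane; 6 3-methylcyclohex-2-en-1-one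
Product: 8 (S)-3-methyl-3-[(R)-4-methyl-3-(triethylsilyloxy)pentyl]cyclohexan-1-one, via Grignard reagent 7 (not isolated)
Conditions: Mg, Et2O, 35 °C; then 6, Cu(OTf)2 (3 mol %), chiral imidazolinium salt (N-heterocyclic carbene precursor, 4 mol %), Et2O, 0 °C
Reagents that add atoms: none
Why: Copper-catalysed asymmetric conjugate addition of a Grignard reagent to a β-methyl cyclic enone; the ligand enantiomer is chosen to give the (S) quaternary carbon (future C1), and since the side chain is already one enantiomer the minor face gives a separable diastereomer.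

Step 6
Reactants: 8 (S)-3-methyl-3-[(R)-4-methyl-3-(triethylsilyloxy)pentyl]cyclohexan-1-one
Product: 9 (5S)-2,5-dimethyl-5-[(R)-4-methyl-3-(triethylsilyloxy)pentyl]cyclohexan-1-one (C2 epimers)
Conditions: LiN(i-Pr)2, THF, −78 °C; MeI, −78 → −20 °C
Reagents that add atoms: iodomethane, CI
Why: Kinetic enolate alkylation; deprotonation should occur at the CH2 remote from the quaternary carbon because the neopentyl side is shielded, and the new methine centre is erased in step 7.

Step 7
Reactants: 9 (5S)-2,5-dimethyl-5-[(R)-4-methyl-3-(triethylsilyloxy)pentyl]cyclohexan-1-one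
Product: 10 (5S)-2,5-dimethyl-5-[(R)-4-methyl-3-(triethylsilyloxy)pentyl]-1-(trimethylsilyloxy)cyclohex-1-ene
Conditions: Me3SiCl, NaI, Et3N, MeCN, rt
Reagents that add atoms: chlorotrimethylsilane, C[Si](C)(C)Cl
Why: Silyl enol ether formation under equilibrating conditions (Me3SiI made in the flask), which should give the tetrasubstituted enol ether toward the methyl-bearing carbon.

Step 8
Reactants: 10 (5S)-2,5-dimethyl-5-[(R)-4-methyl-3-(triethylsilyloxy)pentyl]-1-(trimethylsilyloxy)cyclohex-1-ene
Product: 11 3,6-dimethyl-3-[(R)-4-methyl-3-(triethylsilyloxy)pentyl]-1-(trimethylsilyloxy)bicyclo[4.1.0]heptane (quaternary centre as in 10, cyclopropane diastereomers)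
Conditions: Et2Zn, CH2I2, CH2Cl2, 0 °C → rt
Reagents that add atoms: diiodomethane, ICI
Why: Simmons–Smith cyclopropanation (Furukawa variant) of the electron-rich silyl enol ether; the cyclopropane stereocentres are lost in step 9.

Step 9
Reactants: 11 3,6-dimethyl-3-[(R)-4-methyl-3-(triethylsilyloxy)pentyl]-1-(trimethylsilyloxy)bicyclo[4.1.0]heptane
Product: 13 (S)-3,6-dimethyl-6-[(R)-4-methyl-3-(triethylsilyloxy)pentyl]cyclohept-2-en-1-one, via β-chloro ketone 12 (not isolated)
Conditions: FeCl3, pyridine, DMF, 0 °C → rt; then NaOAc, MeOH, 65 °C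
Reagents that add atoms: none
Why: Saegusa–Ito ring expansion; one-electron oxidation of the siloxycyclopropane cleaves the internal bond to the tertiary radical, chlorine transfer gives the β-chloro ketone, and acetate eliminates HCl to the conjugated β-methyl enone, the aprotic buffered medium being chosen to spare the triethylsilyl ether.

Step 10
Reactants: 13 (S)-3,6-dimethyl-6-[(R)-4-methyl-3-(triethylsilyloxy)pentyl]cyclohept-2-en-1-one; 14 4-acetamidobenzenesulfonyl azide
Product: 16 (S)-7-diazo-3,6-dimethyl-6-[(R)-4-methyl-3-(triethylsilyloxy)pentyl]cyclohept-2-en-1-one, via trifluoroacetyl ketone 15 (not isolated)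
Conditions: LiN(SiMe3)2, THF, −78 °C; CF3CO2CH2CF3; then 14, Et3N, MeCN, rt
Reagents that add atoms: none
Why: Kinetic deprotonation of the enone at its only α′ position (C5), C-trifluoroacetylation and detrifluoroacetylative Regitz diazo transfer, the standard entry to α′-diazo enones; the conjugated alkene makes C5 the only site that can be activated.

Step 11
Reactants: 16 (S)-7-diazo-3,6-dimethyl-6-[(R)-4-methyl-3-(triethylsilyloxy)pentyl]cyclohept-2-en-1-one
Product: 17 (3R,8aS)-6,8a-dimethyl-3-isopropyl-3-(triethylsilyloxy)-2,3,3a,7,8,8a-hexahydroazulen-4(1H)-one (C3a = C5 as formed, either epimer)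
Conditions: Rh2(OAc)4 (1 mol %), CH2Cl2, 40 °C, slow addition of 16
Reagents that add atoms: none
Why: Rh2(OAc)4 expels N2 from 16 to give an electrophilic rhodium carbenoid at C5 that has no β-hydrogen to shift (C1 is quaternary, C6 is a carbonyl) and inserts in one concerted three-centre step into the oxygen-activated tertiary C4–H bond. The closest known reaction type is the dirhodium-carboxylate 1,5 C–H insertion of α-diazo ketones into ether- or silyl-ether-activated C–H bonds. The cyclopentane C1–C2–C3–C4–C5 closes by 1,5-insertion through a five-membered transition state onto the seven-membered ring already in place. C4 becomes quaternary with retention of the configuration set in step 1, since C–C replaces C–H from the front; C5 is created in the same event but is α to the ketone and is fixed only in step 12. The step needs insertion at C4–H to beat Wolff ring contraction, 1,2-shift of a C1 substituent, insertion into the isopropyl methine (six-membered transition state) and dimerisation; the α-silyloxy activation, the five-membered geometry, the quaternary C1 and a low carbenoid concentration should secure it.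

Step 12
Reactants: 17 insertion product (C5 epimers)
Product: 18 (3R,3aR,8aS)-6,8a-dimethyl-3-isopropyl-3-(triethylsilyloxy)-2,3,3a,7,8,8a-hexahydroazulen-4(1H)-one (trans-fused)
Conditions: DBU, toluene, 60 °C, monitored and stopped at equilibrium
Reagents that add atoms: none
Why: Base-mediated epimerisation α to the ketone through the cross-conjugated C5 enolate under thermodynamic control; the trans fusion should prevail because it places the C4 oxygen rather than the isopropyl group syn to C6, and any alkene isomer formed by γ-deprotonation converges on the same dienolate in step 13.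

Step 13
Reactants: 18 trans-fused conjugated enone
Product: 20 (3R,3aR,8aR)-6,8a-dimethyl-3-isopropyl-3-(triethylsilyloxy)-1,2,3,3a,8,8a-hexahydroazulen-4(5H)-one, via potassium dienolate 19 (not isolated)
Conditions: KOt-Bu (excess), t-BuOH–THF, 0 °C; poured into cold AcOH–H2O
Reagents that add atoms: none
Why: Deconjugation of a cyclic enone by kinetic α-protonation of its extended dienolate; excess KOt-Bu forms the more substituted endocyclic dienolate by loss of a C9 proton, and inverse acid quench protonates C7 faster than C9, leaving the C8=C9 bond and the C5 configuration in place.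

Step 14
Reactants: 20 β,γ-unsaturated silyloxy ketone
Product: 21 (3R,3aR,8aR)-3-hydroxy-6,8a-dimethyl-3-isopropyl-1,2,3,3a,8,8a-hexahydroazulen-4(5H)-one
Conditions: HF·pyridine, pyridine, THF, 0 °C
Reagents that add atoms: none
Why: Fluoride cleavage of the silyl ether (Si–F bond formation); pyridine-buffered HF should neither enolise the β,γ-unsaturated ketone nor form the alkoxide needed for retro-aldol opening nor ionise the tertiary carbinol.

Step 15
Reactants: 21 β,γ-unsaturated ketol
Product: 22 (3R,3aS,4S,8aR)-6,8a-dimethyl-3-isopropyl-1,2,3,3a,4,5,8,8a-octahydroazulene-3,4-diol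
Conditions: Me4NBH(OAc)3, MeCN–AcOH, −20 °C
Reagents that add atoms: none
Why: Saksena–Evans hydroxyl-directed reduction; the C4 hydroxyl exchanges an acetate on boron and delivers hydride within a six-membered transition state to the C6 face syn to the C4–O bond, overriding external attack anti to the C1 methyl and giving the 1,3-anti diol with the C6 hydroxyl trans to that methyl.

Step 16
Reactants: 22 diol; 23 2,2-dimethyl-4H-1,3-benzodioxin-4-one
Product: 24 (3R,3aS,4S,8aR)-3-hydroxy-6,8a-dimethyl-3-isopropyl-1,2,3,3a,4,5,8,8a-octahydroazulen-4-yl 2-hydroxybenzoate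
Conditions: NaN(SiMe3)2 (1.1 equiv), THF, 0 °C; then 23, 0 °C → rt; AcOH quench
Reagents that add atoms: none
Why: Transesterification by alkoxide ring-opening of the salicylic acid acetonide with loss of acetone; the secondary C6 alkoxide is acylated while the hindered tertiary C4 hydroxyl does not compete, the phenol is released directly, and no stereocentre is touched.

**Compound list**

1 | methyl 4-methyl-3-oxopentanoate | CC(C)C(=O)CC(=O)OC | starting material
2 | methyl (R)-3-hydroxy-4-methylpentanoate | CC(C)[C@H](O)CC(=O)OC | intermediate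
3 | methyl (R)-4-methyl-3-(triethylsilyloxy)pentanoate | CC(C)[C@H](O[Si](CC)(CC)CC)CC(=O)OC | intermediate
4 | (R)-4-methyl-3-(triethylsilyloxy)pentan-1-ol | CC(C)[C@H](O[Si](CC)(CC)CC)CCO | intermediate
5 | (R)-1-bromo-4-methyl-3-(triethylsilyloxy)pentane | CC(C)[C@H](O[Si](CC)(CC)CC)CCBr | intermediate
6 | 3-methylcyclohex-2-en-1-one | CC1=CC(=O)CCC1 | starting material
7 | (R)-[4-methyl-3-(triethylsilyloxy)pentyl]magnesium bromide | CC(C)[C@H](O[Si](CC)(CC)CC)CC[Mg]Br | intermediate (not isolated)
8 | (S)-3-methyl-3-[(R)-4-methyl-3-(triethylsilyloxy)pentyl]cyclohexan-1-one | O=C1C[C@](C)(CC[C@@H](O[Si](CC)(CC)CC)C(C)C)CCC1 | intermediate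
9 | (5S)-2,5-dimethyl-5-[(R)-4-methyl-3-(triethylsilyloxy)pentyl]cyclohexan-1-one, C2 epimers | CC1CC[C@@](C)(CC[C@@H](O[Si](CC)(CC)CC)C(C)C)CC1=O | intermediate
10 | (5S)-2,5-dimethyl-5-[(R)-4-methyl-3-(triethylsilyloxy)pentyl]-1-(trimethylsilyloxy)cyclohex-1-ene | CC1=C(O[Si](C)(C)C)C[C@](C)(CC[C@@H](O[Si](CC)(CC)CC)C(C)C)CC1 | intermediate
11 | 3,6-dimethyl-3-[(R)-4-methyl-3-(triethylsilyloxy)pentyl]-1-(trimethylsilyloxy)bicyclo[4.1.0]heptane, cyclopropane diastereomers | CC12CC[C@@](C)(CC[C@@H](O[Si](CC)(CC)CC)C(C)C)CC1(O[Si](C)(C)C)C2 | intermediate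
12 | 3-chloro-3,6-dimethyl-6-[(R)-4-methyl-3-(triethylsilyloxy)pentyl]cycloheptan-1-one | CC1(Cl)CC[C@@](C)(CC[C@@H](O[Si](CC)(CC)CC)C(C)C)CC(=O)C1 | intermediate (not isolated)
13 | (S)-3,6-dimethyl-6-[(R)-4-methyl-3-(triethylsilyloxy)pentyl]cyclohept-2-en-1-one | CC1=CC(=O)C[C@](C)(CC[C@@H](O[Si](CC)(CC)CC)C(C)C)CC1 | intermediate
14 | 4-acetamidobenzenesulfonyl azide | CC(=O)Nc1ccc(cc1)S(=O)(=O)N=[N+]=[N-] | starting material
15 | 3,6-dimethyl-6-[(R)-4-methyl-3-(triethylsilyloxy)pentyl]-7-(trifluoroacetyl)cyclohept-2-en-1-one | CC1=CC(=O)C(C(=O)C(F)(F)F)[C@](C)(CC[C@@H](O[Si](CC)(CC)CC)C(C)C)CC1 | intermediate (not isolated)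
16 | (S)-7-diazo-3,6-dimethyl-6-[(R)-4-methyl-3-(triethylsilyloxy)pentyl]cyclohept-2-en-1-one | CC1=CC(=O)C(=[N+]=[N-])[C@](C)(CC[C@@H](O[Si](CC)(CC)CC)C(C)C)CC1 | intermediate
17 | (3R,8aS)-6,8a-dimethyl-3-isopropyl-3-(triethylsilyloxy)-2,3,3a,7,8,8a-hexahydroazulen-4(1H)-one, C3a (C5) epimers | CC1=CC(=O)C2[C@@](C)(CC1)CC[C@@]2(O[Si](CC)(CC)CC)C(C)C | intermediate
18 | (3R,3aR,8aS)-6,8a-dimethyl-3-isopropyl-3-(triethylsilyloxy)-2,3,3a,7,8,8a-hexahydroazulen-4(1H)-one | CC1=CC(=O)[C@@H]2[C@@](C)(CC1)CC[C@@]2(O[Si](CC)(CC)CC)C(C)C | intermediate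
19 | potassium dienolate of 18 (C6 enolate, C6=C7 and C8=C9) | CC1=CC[C@@]2(C)CC[C@@](O[Si](CC)(CC)CC)(C(C)C)[C@@H]2C([O-])=C1.[K+] | intermediate (not isolated)
20 | (3R,3aR,8aR)-6,8a-dimethyl-3-isopropyl-3-(triethylsilyloxy)-1,2,3,3a,8,8a-hexahydroazulen-4(5H)-one | CC1=CC[C@@]2(C)CC[C@@](O[Si](CC)(CC)CC)(C(C)C)[C@@H]2C(=O)C1 | intermediate
21 | (3R,3aR,8aR)-3-hydroxy-6,8a-dimethyl-3-isopropyl-1,2,3,3a,8,8a-hexahydroazulen-4(5H)-one | CC1=CC[C@@]2(C)CC[C@@](O)(C(C)C)[C@@H]2C(=O)C1 | intermediate
22 | (3R,3aS,4S,8aR)-6,8a-dimethyl-3-isopropyl-1,2,3,3a,4,5,8,8a-octahydroazulene-3,4-diol | CC1=CC[C@@]2(C)CC[C@@](O)(C(C)C)[C@@H]2[C@@H](O)C1 | intermediate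
23 | 2,2-dimethyl-4H-1,3-benzodioxin-4-one | CC1(C)OC(=O)c2ccccc2O1 | starting material
24 | (3R,3aS,4S,8aR)-3-hydroxy-6,8a-dimethyl-3-isopropyl-1,2,3,3a,4,5,8,8a-octahydroazulen-4-yl 2-hydroxybenzoate | CC1=CC[C@@]2(C)CC[C@@](O)(C(C)C)[C@@H]2[C@@H](OC(=O)c2ccccc2O)C1 | target

**Count**

Total steps: 16. Longest linear sequence: 16 steps (1 → 24; compounds 6, 14 and 23 are purchased).

**Steps most likely to fail**

Step 11. The carbenoid may be consumed before it reaches the crowded C4–H bond, by Wolff ring contraction, 1,2-shift of a C1 substituent, insertion into the isopropyl methine or dimerisation.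

Step 13. Part of the dienolate may be protonated at C9, or excess alkoxide may re-enolise the product during the quench, so that the double bond returns to conjugation; long exposure may also expel silanolate from the C5 enolate. The fallback traps the dienol on oxygen first and sets out from 18. Enol acetylation (isopropenyl acetate, catalytic TsOH) would give the C6 enol acetate of 18 with C6=C7 and C8=C9 double bonds F1, an isolable compound whose diene regiochemistry can be secured by purification. Two equivalents of MeLi (THF, −78 °C) would cleave the acetate to the lithium dienolate without protic solvent, and AcOH quench at −78 °C would return the route at 20.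

Step 14. Cleavage of the hindered tertiary silyl ether may be slow, and during the long exposure the C8=C9 bond may drift into conjugation or the freed ketol may open by retro-aldol reaction. The fallback takes the ketone out of play during desilylation and sets out from 20. NaBH4 (MeOH, 0 °C) would reduce the ketone, by external attack anti to the C1 methyl, to (3R,3aS,4R,8aR)-6,8a-dimethyl-3-isopropyl-3-(triethylsilyloxy)-1,2,3,3a,4,5,8,8a-octahydroazulen-4-ol F2. Bu4NF (THF) could then remove the silyl group without restriction to give (3R,3aS,4R,8aR)-6,8a-dimethyl-3-isopropyl-1,2,3,3a,4,5,8,8a-octahydroazulene-3,4-diol F3. Dess–Martin periodinane buffered with NaHCO3 would oxidise only the secondary alcohol and return the route at 21.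

Further compounds
F1 | step 13 | C6 enol acetate of 18 (C6=C7 and C8=C9 double bonds) | CC1=CC[C@@]2(C)CC[C@@](O[Si](CC)(CC)CC)(C(C)C)[C@@H]2C(OC(C)=O)=C1
F2 | step 14 | (3R,3aS,4R,8aR)-6,8a-dimethyl-3-isopropyl-3-(triethylsilyloxy)-1,2,3,3a,4,5,8,8a-octahydroazulen-4-ol | CC1=CC[C@@]2(C)CC[C@@](O[Si](CC)(CC)CC)(C(C)C)[C@@H]2[C@H](O)C1
F3 | step 14 | (3R,3aS,4R,8aR)-6,8a-dimethyl-3-isopropyl-1,2,3,3a,4,5,8,8a-octahydroazulene-3,4-diol | CC1=CC[C@@]2(C)CC[C@@](O)(C(C)C)[C@@H]2[C@H](O)C1
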